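(The runs were computed on assumed constants, and the scatter is random.)

A one-step world, electrophile plus nucleophile to product, takes equal charges down together towards nothing, yet the ash run stands at 40% electrophile after 3.00 d.

in all of them: electrophile 0.020 M
- ash: nucleophile 0.020 M; buffer base 4 mM; buffer acid 0.056 M; run made earlier
- birch: nucleophile 0.020 M; buffer base 4 mM; buffer acid 0.088 M; run made earlier
- alder: nucleophile 0.020 M; buffer base 2 mM; buffer acid 0.040 M; run made earlier
- flask: nucleophile 0.0200 M; buffer base 4.00 mM; buffer acid 0.0400 M; time 2.5 d

| run | time / d | electrophile / % | product / % |
|---|---|---|---|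
| ash | 0.250 | 59 | 39 |
| ash | 0.417 | 50 | 48 |
| ash | 0.833 | 42 | 55 |
| ash | 1.67 | 43 | 60 |
| ash | 3.00 | 40 | 60 |
| birch | 0.625 | 48 | 53 |
| birch | 1.25 | 42 | 57 |
| birch | 1.67 | 40 | 61 |
| birch | 2.50 | 40 | 61 |
| birch | 3.00 | 39 | 61 |
| alder | 0.250 | 61 | 41 |
| alder | 0.417 | 52 | 46 |
| alder | 0.833 | 48 | 56 |
| alder | 1.67 | 44 | 55 |
| alder | 3.00 | 44 | 58 |

(readings scatter by 1.5 percentage points)

- the analysis behind the earlier runs scatters by 1.5 percentage points, standard deviation
- a reading or a percentage of product counts all its forms, free or not
- the earlier runs do not show the pH; that part of a forecast is a guess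

- part of the electrophile that has reacted at 2.5 d
- pH of the solution at 2.5 d

Birch, with 0.088 M of buffer acid against the 0.056 M in ash, levels off in much the same place. Alder, with half the buffer base of ash and also less buffer acid, reads more electrophile at its last point, 44%.

The reckoning offered here, which is not the forecast's, supposes that each product frees one acid. Buffer base takes that acid up first and nucleophile afterwards, so past that point each product costs two nucleophiles. The nucleophile charge plus the buffer-base charge, over twice the electrophile charge, is then the part of the electrophile that can react. For the flask this is 60.0%, the stop share s.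

The test is against the last readings. Ash has s = 60.0% and reads 60.0% reacted, birch has s = 60.0% and reads 61.0% reacted, and alder has s = 55.0% and reads 56.0% reacted, against a scatter of 1.5 percentage points. So far as these readings go, s tracks the extent, but the pH stands outside it and remains a guess.

The forecast gave 57% and pH 4.2, noting that “Conversion seems to rise slightly with buffer acid”. The stop share stands higher.

The flask gives 60.1% and pH 4.05.

    electrophile + nucleophile → acid + product + leaving group (k = 7.30 M⁻¹ h⁻¹)
    buffer acid ⇌ buffer base + acid, settled at all times (K = 1.60 × 10⁻⁹ M)
    crystals ⇌ product, rate k3*(cs3 - [product]) while solid is left; crystals form when [product] > cs3 (solubility = 9.70 mM, k = 3.60 h⁻¹)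
    protonated nucleophile ⇌ nucleophile + acid, settled at all times (K = 4.00 × 10⁻⁷ M)

Beside s = 60.0%, the flask's nucleophile is the limiting reagent: at 2.50 d, 0.18% of its charge is free, less than the 40% of the electrophile charge still there, and 0.00794 M stands as protonated nucleophile. Both forecast values lie within their margins, but the electrophile charge moves the answer: at 0.0219 M, the other charges and the time held, it has shifted by 5 points. The same reckoning on the neighbour flask with 0.080 M of electrophile gives s = 15.0%, and at 2.50 d that neighbour flask has reacted 15.3% of its electrophile.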